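The bond between furan C4 and the chain stereocentre C5 is the disconnection on which the route rests. C5 sits β to C7, the sp2 CH of the C7=C8 prenyl double bond. With C7 taken back to an aldehyde, C5 becomes the β-carbon of an E-enal made from (R)-monomethyl 3-methylglutarate, which supplies C3. The key step is a rhodium/chiral diene-catalysed asymmetric 1,4-addition of a 5-arylfuran-3-ylboronic acid (hydroquinone masked as bis-TIPS ether). It forms this bond, sets C5 under catalyst control and unites both halves in one operation. Boron directs bonding to the furan β-carbon C4, not to the nucleophilic α-carbon. Isopropylidene Wittig olefination and global deprotection finish the route.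

Key step: step 7

Remark: chain atoms are numbered as in the target acid (C1 = CO2H, C3 = CHMe, C5 = CH-furyl, C7=C8 = alkene); the target is (3R,5S). Compounds 1, 3 and 10 are taken as catalogue chemicals. Assumption: the sense of induction of the diene ligand on this acyclic E-enal follows the carbonyl-avoidance model; it should be confirmed on a simple model enal, and the antipodal ligand used if the sense is reversed.

Step 1
Reactants: 1 2-bromobenzene-1,4-diol (bromohydroquinone)
Product: 2 2-bromo-1,4-bis(triisopropylsilyloxy)benzene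
Conditions: TIPSCl, imidazole, DMAP (cat.), DMF, rt to 40 °C
Reagents that add atoms: triisopropylsilyl chloride, CC(C)[Si](Cl)(C(C)C)C(C)C
Why: Imidazole-mediated silyl ether formation on both phenols; TIPS is chosen because it should survive organolithium, aqueous base and ylide chemistry and fall to fluoride at the end.

Step 2
Reactants: 2 2-bromo-1,4-bis(triisopropylsilyloxy)benzene; 3 2,4-dibromofuran
Product: 6 4-bromo-2-[2,5-bis(triisopropylsilyloxy)phenyl]furan, via aryllithium 4 (not isolated), via arylzinc chloride 5 (not isolated)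
Conditions: n-BuLi, THF, −78 °C; ZnCl2, −78 °C to rt; 3, Pd(PPh3)4 (cat.), THF, 50 °C
Reagents that add atoms: none
Why: Bromine–lithium exchange and zincation give an arylzinc for a Negishi coupling at C2–Br of 3, the α-C–Br bond being the faster site of oxidative addition, so C4–Br is kept; prompt zincation at −78 °C should forestall O-to-C silyl migration in the ortho-silyloxy aryllithium.

Step 3
Reactants: 6 4-bromo-2-[2,5-bis(triisopropylsilyloxy)phenyl]furan
Product: 9 {5-[2,5-bis(triisopropylsilyloxy)phenyl]furan-3-yl}boronic acid, via 3-furyllithium 7 (not isolated), via lithium triisopropoxyborate 8 (not isolated)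
Conditions: B(OiPr)3, THF/toluene, −78 °C, n-BuLi added dropwise (in situ quench); then aq. NH4Cl/dil. HCl to pH 5
Reagents that add atoms: triisopropyl borate, CC(C)OB(OC(C)C)OC(C)C; water, O
Why: Lithiation–borylation: bromine–lithium exchange at furan C4 in the presence of the borate should trap the 3-furyllithium before it can isomerise to the α-lithio furan, and mild hydrolysis of the ate complex gives the boronic acid.

Step 4
Reactants: 10 (3R)-5-methoxy-3-methyl-5-oxopentanoic acid ((R)-monomethyl 3-methylglutarate)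
Product: 11 methyl (3R)-5-hydroxy-3-methylpentanoate
Conditions: BH3·SMe2, THF, −10 °C to rt; MeOH quench
Reagents that add atoms: none
Why: Chemoselective borane reduction: the free acid is reduced through its acyloxyborane much faster than the methyl ester; C3 is untouched, and the hydroxy ester is carried on at once to avoid lactonisation.

Step 5
Reactants: 11 methyl (3R)-5-hydroxy-3-methylpentanoate
Product: 12 methyl (3R)-3-methyl-5-oxopentanoate
Conditions: TEMPO (cat.), PhI(OAc)2, CH2Cl2, rt
Reagents that add atoms: none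
Why: Oxoammonium (TEMPO/PhI(OAc)2) oxidation should stop at the aldehyde under non-basic conditions, leaving the ester and the β-stereocentre alone.

Step 6
Reactants: 12 methyl (3R)-3-methyl-5-oxopentanoate
Product: 13 methyl (3R,5E)-3-methyl-7-oxohept-5-enoate
Conditions: Ph3P=CHCHO, toluene, 80 °C
Reagents that add atoms: (triphenylphosphoranylidene)acetaldehyde, O=CC=P(c1ccccc1)(c1ccccc1)c1ccccc1
Why: Wittig reaction with the stabilised formylmethylene ylide gives the two-carbon homologated E-enal; the less electrophilic enal product should resist a second homologation at limited ylide excess.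

Step 7
Reactants: 9 {5-[2,5-bis(triisopropylsilyloxy)phenyl]furan-3-yl}boronic acid; 13 methyl (3R,5E)-3-methyl-7-oxohept-5-enoate
Product: 14 methyl (3R,5S)-5-{5-[2,5-bis(triisopropylsilyloxy)phenyl]furan-3-yl}-3-methyl-7-oxoheptanoate
Conditions: [RhCl(C2H4)2]2 (cat.), (R,R)-Ph-bod* [(1R,4R)-2,5-diphenylbicyclo[2.2.2]octa-2,5-diene] (cat.), KOH (0.1–0.2 equiv), 1,4-dioxane/H2O 10:1, 25–30 °C
Reagents that add atoms: none
Why: This is a Hayashi–Miyaura-type rhodium/chiral diene-catalysed asymmetric 1,4-addition of a heteroarylboronic acid to an enal: B-to-Rh transmetalation of 9 gives a furan-3-yl–Rh(I)(diene) species, the enal binds through C5=C6, syn migratory insertion forms the furan C4–C5 bond at the boron-bearing carbon, and water protonates the oxa-π-allyl rhodium intermediate to release the aldehyde and Rh–OH. No ring is closed. The new stereocentre C5 is set by the ligand (catalyst control): the furyl group must arrive on the Si face of C5 (the C5-Si/C6-Re face of the E-enal) to give 5S, and (R,R)-Ph-bod* is expected to do so if the formyl group avoids the ligand phenyl, the same sense that converts cyclohex-2-enone into the (R)-adduct; the acyclic, 1,3-remote C3 methyl centre should exert little bias. The step needs 1,4- over 1,2-addition (diene ligands favour conjugate addition to enals where phosphine ligands give carbinols), bonding at furan C4 and not at the nucleophilic α-carbon (secured by ipso transfer from boron), and little protodeboronation or aldol chemistry (a 3-furylboronic acid is far more robust than a 2-furyl one; low hydroxide loading near room temperature).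

Step 8
Reactants: 14 methyl (3R,5S)-5-{5-[2,5-bis(triisopropylsilyloxy)phenyl]furan-3-yl}-3-methyl-7-oxoheptanoate
Product: 15 methyl (3R,5S)-5-{5-[2,5-bis(triisopropylsilyloxy)phenyl]furan-3-yl}-3,8-dimethylnon-7-enoate
Conditions: i-PrPPh3I, n-BuLi, THF, 0 °C; then 14, −78 °C to rt
Reagents that add atoms: isopropyltriphenylphosphonium iodide, CC(C)[P+](c1ccccc1)(c1ccccc1)c1ccccc1.[I-]
Why: Wittig olefination with the non-stabilised isopropylidene ylide converts the aldehyde into the C7=C8 alkene (no E/Z issue); the ylide should attack the aldehyde far faster than the methyl ester at low temperature, and C5, being β to the carbonyl, cannot epimerise.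

Step 9
Reactants: 15 methyl (3R,5S)-5-{5-[2,5-bis(triisopropylsilyloxy)phenyl]furan-3-yl}-3,8-dimethylnon-7-enoate
Product: 17 (3R,5S)-5-[5-(2,5-dihydroxyphenyl)furan-3-yl]-3,8-dimethylnon-7-enoic acid, via hydroquinone methyl ester 16 (not isolated)
Conditions: TBAF, THF, 0 °C, Ar; then LiOH, MeOH/H2O (degassed), rt; then 1 M HCl/Na2S2O4 work-up
Reagents that add atoms: lithium hydroxide, [Li+].[OH-]
Why: Fluoride desilylation of both aryl silyl ethers followed by saponification of the methyl ester in the same flask; exclusion of oxygen and an acidic, dithionite-containing work-up should keep the hydroquinone from oxidising, and neither stereocentre is base-labile.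

Compound list
1 | 2-bromobenzene-1,4-diol (bromohydroquinone) | Oc1ccc(O)c(Br)c1 | starting material
2 | 2-bromo-1,4-bis(triisopropylsilyloxy)benzene | Brc1cc(O[Si](C(C)C)(C(C)C)C(C)C)ccc1O[Si](C(C)C)(C(C)C)C(C)C | intermediate
3 | 2,4-dibromofuran | Brc1coc(Br)c1 | starting material
4 | [2,5-bis(triisopropylsilyloxy)phenyl]lithium | [Li]c1cc(O[Si](C(C)C)(C(C)C)C(C)C)ccc1O[Si](C(C)C)(C(C)C)C(C)C | intermediate
5 | [2,5-bis(triisopropylsilyloxy)phenyl]zinc chloride | Cl[Zn]c1cc(O[Si](C(C)C)(C(C)C)C(C)C)ccc1O[Si](C(C)C)(C(C)C)C(C)C | intermediate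
6 | 4-bromo-2-[2,5-bis(triisopropylsilyloxy)phenyl]furan | Brc1coc(-c2cc(O[Si](C(C)C)(C(C)C)C(C)C)ccc2O[Si](C(C)C)(C(C)C)C(C)C)c1 | intermediate
7 | {5-[2,5-bis(triisopropylsilyloxy)phenyl]furan-3-yl}lithium | [Li]c1coc(-c2cc(O[Si](C(C)C)(C(C)C)C(C)C)ccc2O[Si](C(C)C)(C(C)C)C(C)C)c1 | intermediate
8 | lithium {5-[2,5-bis(triisopropylsilyloxy)phenyl]furan-3-yl}triisopropoxyborate | [Li+].CC(C)O[B-](OC(C)C)(OC(C)C)c1coc(-c2cc(O[Si](C(C)C)(C(C)C)C(C)C)ccc2O[Si](C(C)C)(C(C)C)C(C)C)c1 | intermediate
9 | {5-[2,5-bis(triisopropylsilyloxy)phenyl]furan-3-yl}boronic acid | OB(O)c1coc(-c2cc(O[Si](C(C)C)(C(C)C)C(C)C)ccc2O[Si](C(C)C)(C(C)C)C(C)C)c1 | intermediate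
10 | (3R)-5-methoxy-3-methyl-5-oxopentanoic acid ((R)-monomethyl 3-methylglutarate) | OC(=O)C[C@@H](C)CC(=O)OC | starting material
11 | methyl (3R)-5-hydroxy-3-methylpentanoate | OCC[C@@H](C)CC(=O)OC | intermediate
12 | methyl (3R)-3-methyl-5-oxopentanoate | O=CC[C@@H](C)CC(=O)OC | intermediate
13 | methyl (3R,5E)-3-methyl-7-oxohept-5-enoate | O=C/C=C/C[C@@H](C)CC(=O)OC | intermediate
14 | methyl (3R,5S)-5-{5-[2,5-bis(triisopropylsilyloxy)phenyl]furan-3-yl}-3-methyl-7-oxoheptanoate | O=CC[C@H](C[C@@H](C)CC(=O)OC)c1coc(-c2cc(O[Si](C(C)C)(C(C)C)C(C)C)ccc2O[Si](C(C)C)(C(C)C)C(C)C)c1 | intermediate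
15 | methyl (3R,5S)-5-{5-[2,5-bis(triisopropylsilyloxy)phenyl]furan-3-yl}-3,8-dimethylnon-7-enoate | CC(C)=CC[C@H](C[C@@H](C)CC(=O)OC)c1coc(-c2cc(O[Si](C(C)C)(C(C)C)C(C)C)ccc2O[Si](C(C)C)(C(C)C)C(C)C)c1 | intermediate
16 | methyl (3R,5S)-5-[5-(2,5-dihydroxyphenyl)furan-3-yl]-3,8-dimethylnon-7-enoate | CC(C)=CC[C@H](C[C@@H](C)CC(=O)OC)c1coc(-c2cc(O)ccc2O)c1 | intermediate
17 | (3R,5S)-5-[5-(2,5-dihydroxyphenyl)furan-3-yl]-3,8-dimethylnon-7-enoic acid | CC(C)=CC[C@H](C[C@@H](C)CC(=O)O)c1coc(-c2cc(O)ccc2O)c1 | target

Total step count: 9. Longest linear sequence: 6 steps (steps 1–3 or 4–6, then 7–9).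

Steps most likely to fail

Step 7. The furyl–rhodium species may add 1,2 to the aldehyde of 13 or 14, the enal may undergo hydroxide-mediated aldol condensation or deconjugation, or protodeboronation may outrun insertion. The fallback keeps a free aldehyde out of the bond-forming step. It sets out from 12, which is converted by Wittig reaction with N-methoxy-N-methyl-2-(triphenylphosphoranylidene)acetamide (CH2Cl2, rt to 40 °C) into the Weinreb enamide methyl (3R,5E)-7-[methoxy(methyl)amino]-3-methyl-7-oxohept-5-enoate F1. Rhodium/chiral diene 1,4-addition of 9 to F1 (same catalyst, 40–50 °C), a substrate class that cannot undergo 1,2-addition or aldol reactions, should give methyl (3R,5S)-5-{5-[2,5-bis(triisopropylsilyloxy)phenyl]furan-3-yl}-7-[methoxy(methyl)amino]-3-methyl-7-oxoheptanoate F2. Chemoselective reduction of the Weinreb amide with the Schwartz reagent Cp2Zr(H)Cl (THF, rt), which should leave the methyl ester alone, brings the route back at 14.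

Step 3. The 4-lithiofuran may isomerise by proton transfer to the more stable α-lithio furan, so that boron ends up on the wrong carbon, or the boronic acid may protodeboronate during acidic work-up. The fallback avoids the organolithium and sets out from 6. Palladium-catalysed Miyaura borylation (B2pin2, Pd(dppf)Cl2, KOAc, dioxane, 85 °C) should give 2-{5-[2,5-bis(triisopropylsilyloxy)phenyl]furan-3-yl}-4,4,5,5-tetramethyl-1,3,2-dioxaborolane F3. Transesterification with diethanolamine (Et2O, rt) gives the crystalline diethanolamine boronate 2-{5-[2,5-bis(triisopropylsilyloxy)phenyl]furan-3-yl}-1,3,6,2-dioxazaborocane F4. Brief biphasic hydrolysis (dil. HCl/EtOAc) brings the route back at 9.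

Step 2. The ortho-silyloxy aryllithium may undergo O-to-C silyl migration before zincation, or site selectivity may erode (coupling at C4–Br, double arylation). The fallback uses a boron nucleophile made without lithium and sets out from 2. Miyaura borylation (B2pin2, Pd(dppf)Cl2, KOAc, dioxane, 90 °C) should give 2-[2,5-bis(triisopropylsilyloxy)phenyl]-4,4,5,5-tetramethyl-1,3,2-dioxaborolane F5. Suzuki–Miyaura coupling of F5 with a slight excess of 3 (Pd(PPh3)4, aq. Na2CO3, DME, 70 °C) at the more reactive C2–Br brings the route back at 6.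

Further compounds
F1 | step 7 | methyl (3R,5E)-7-[methoxy(methyl)amino]-3-methyl-7-oxohept-5-enoate | CON(C)C(=O)/C=C/C[C@@H](C)CC(=O)OC
F2 | step 7 | methyl (3R,5S)-5-{5-[2,5-bis(triisopropylsilyloxy)phenyl]furan-3-yl}-7-[methoxy(methyl)amino]-3-methyl-7-oxoheptanoate | CON(C)C(=O)C[C@H](C[C@@H](C)CC(=O)OC)c1coc(-c2cc(O[Si](C(C)C)(C(C)C)C(C)C)ccc2O[Si](C(C)C)(C(C)C)C(C)C)c1
F3 | step 3 | 2-{5-[2,5-bis(triisopropylsilyloxy)phenyl]furan-3-yl}-4,4,5,5-tetramethyl-1,3,2-dioxaborolane | CC1(C)OB(OC1(C)C)c1coc(-c2cc(O[Si](C(C)C)(C(C)C)C(C)C)ccc2O[Si](C(C)C)(C(C)C)C(C)C)c1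
F4 | step 3 | 2-{5-[2,5-bis(triisopropylsilyloxy)phenyl]furan-3-yl}-1,3,6,2-dioxazaborocane | C1COB(OCCN1)c1coc(-c2cc(O[Si](C(C)C)(C(C)C)C(C)C)ccc2O[Si](C(C)C)(C(C)C)C(C)C)c1
F5 | step 2 | 2-[2,5-bis(triisopropylsilyloxy)phenyl]-4,4,5,5-tetramethyl-1,3,2-dioxaborolane | CC1(C)OB(OC1(C)C)c1cc(O[Si](C(C)C)(C(C)C)C(C)C)ccc1O[Si](C(C)C)(C(C)C)C(C)C
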